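**Retrosynthetic overview**

- The (13Z)-enal side chain is attached last at C12 (sp3–sp2 cross-coupling, then oxidation); this leads back to a 13,14,15,16-tetranor decalin that already carries C2, C4, C5, C7, C9 and C10 correctly.
- Key disconnection: the C5–C10 bond (ring A) and the C7–C8 bond (ring B) of that decalin are opened together to an acyclic enal/alkene/alkyne chain. In the forward sense one iron-hydride radical cascade closes ring A first (tertiary C10 radical onto C5 of the enal) and then ring B (C8 vinyl radical onto the C7 aldehyde).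
- Enabling feature: C10 is a methyl-bearing quaternary carbon bonded to C5, C5 lies β to the C7 carbinol, and C7 sits in ring B next to the exocyclic C8=C17 methylene. These are the imprints of a radical addition to a C5=C6–C7=O enal and of an alkyne–aldehyde reductive closure, which share the C5–C6–C7 unit.
- The acyclic precursor comes from a Johnson–Claisen rearrangement (temporary C1 carbinol relays chirality to C9, adds C11–C12) after a Nozaki–Hiyama–Kishi union of a C1 aldehyde with a C8–C9–C10 alkenyl iodide.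
- Only C2 is bought (glutamic-acid-derived lactone); C4 is set by sequential lactone alkylation, and C1 (temporary), C9, C5, C10 and C7 are relayed from it by substrate control.

Key step: step 17

Remark (assumption): labdane numbering (C1 to C20) is used for every intermediate; Tr, PMB and TBS stand for triphenylmethyl, 4-methoxybenzyl and tert-butyldimethylsilyl; lactone 1 and 4-methoxybenzyl chloromethyl ether are taken as purchasable.

**Route**

Step 1
Reactants: 1 (S)-5-[(trityloxy)methyl]dihydrofuran-2(3H)-one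
Product: 2 (3S,5S)-3-[(PMB-oxy)methyl]-5-[(trityloxy)methyl]dihydrofuran-2(3H)-one (3,5-trans)
Conditions: LiN(i-Pr)2, THF, −78 °C; then 4-MeOC6H4CH2OCH2Cl, −78 to −40 °C
Reagents that add atoms: 4-methoxybenzyl chloromethyl ether, COc1ccc(COCCl)cc1
Why: The lithium enolate of the γ-substituted butyrolactone is alkylated by the reactive α-chloro ether on the face opposite the bulky trityloxymethyl group (substrate-controlled enolate alkylation), and this centre is reset in step 2.

Step 2
Reactants: 2 (3S,5S)-3-[(PMB-oxy)methyl]-5-[(trityloxy)methyl]dihydrofuran-2(3H)-one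
Product: 3 (3R,5S)-3-[(PMB-oxy)methyl]-3-methyl-5-[(trityloxy)methyl]dihydrofuran-2(3H)-one
Conditions: LiN(i-Pr)2, THF, −78 °C; then MeI, DMPU, −78 to −30 °C
Reagents that add atoms: iodomethane, CI
Why: After re-enolisation iodomethane again enters anti to the trityloxymethyl group (sequential dialkylation of a γ-substituted butyrolactone enolate), so that quaternary C4 carries methyl trans and the future C19 arm cis to the C1 arm, as the target requires.

Step 3
Reactants: 3 (3R,5S)-3-[(PMB-oxy)methyl]-3-methyl-5-[(trityloxy)methyl]dihydrofuran-2(3H)-one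
Product: 4 (3R,5S)-3-[(PMB-oxy)methyl]-3-methyl-5-[(trityloxy)methyl]tetrahydrofuran-2-ol (anomer mixture)
Conditions: i-Bu2AlH, CH2Cl2, −78 °C
Reagents that add atoms: none
Why: Partial reduction of the hindered α-quaternary lactone with i-Bu2AlH at low temperature should stop at the lactol without touching a stereocentre.

Step 4
Reactants: 4 (3R,5S)-3-[(PMB-oxy)methyl]-3-methyl-5-[(trityloxy)methyl]tetrahydrofuran-2-ol
Product: 5 ethyl (2E,4S,6S)-6-hydroxy-4-[(PMB-oxy)methyl]-4-methyl-7-(trityloxy)hept-2-enoate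
Conditions: Ph3P=CHCO2Et, PhCO2H (cat.), toluene, 90 °C
Reagents that add atoms: ethyl (triphenylphosphoranylidene)acetate, CCOC(=O)C=P(c1ccccc1)(c1ccccc1)c1ccccc1
Why: The open hydroxy-aldehyde form of the lactol is trapped by the stabilised ylide (Wittig reaction), which should give the (E)-enoate, free the C2 hydroxyl and turn the former lactone carbon into C5.

Step 5
Reactants: 5 ethyl (2E,4S,6S)-6-hydroxy-4-[(PMB-oxy)methyl]-4-methyl-7-(trityloxy)hept-2-enoate
Product: 6 ethyl (2E,4S,6S)-6-(TBS-oxy)-4-[(PMB-oxy)methyl]-4-methyl-7-(trityloxy)hept-2-enoate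
Conditions: TBSOTf, 2,6-lutidine, CH2Cl2, −78 to 0 °C
Reagents that add atoms: tert-butyldimethylsilyl triflate, CC(C)(C)[Si](C)(C)OS(=O)(=O)C(F)(F)F
Why: Silyl triflate with a hindered base silylates the secondary C2 alcohol (silyl ether formation), and the bulky silyloxy group later anchors the conformation in the key step.

Step 6
Reactants: 6 ethyl (2E,4S,6S)-6-(TBS-oxy)-4-[(PMB-oxy)methyl]-4-methyl-7-(trityloxy)hept-2-enoate
Product: 7 ethyl (2E,4S,6S)-6-(TBS-oxy)-7-hydroxy-4-[(PMB-oxy)methyl]-4-methylhept-2-enoate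
Conditions: HCO2H, Et2O, rt, then aqueous work-up
Reagents that add atoms: none
Why: The trityl ether ionises in formic acid much faster than the secondary silyl ether or the PMB ether (acid-labile trityl cleavage), which should free the primary C1 alcohol.

Step 7
Reactants: 7 ethyl (2E,4S,6S)-6-(TBS-oxy)-7-hydroxy-4-[(PMB-oxy)methyl]-4-methylhept-2-enoate
Product: 8 ethyl (2E,4S,6S)-6-(TBS-oxy)-4-[(PMB-oxy)methyl]-4-methyl-7-oxohept-2-enoate
Conditions: Dess–Martin periodinane, NaHCO3, CH2Cl2, 0 °C to rt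
Reagents that add atoms: none
Why: Buffered Dess–Martin oxidation should give the α-silyloxy aldehyde without epimerisation at C2 and leave the enoate untouched.

Step 8
Reactants: 9 3-(trimethylsilyl)prop-2-ynal
Product: 10 (Z)-(4-iodopent-3-en-1-yn-1-yl)trimethylsilane
Conditions: EtPPh3Br, n-BuLi, THF, −78 °C; I2; NaN(SiMe3)2; then 9, −78 °C
Reagents that add atoms: ethyltriphenylphosphonium bromide, CC[P+](c1ccccc1)(c1ccccc1)c1ccccc1.[Br-]; iodine, II
Why: The α-iodoethylidene ylide made in the flask olefinates the ynal with the cis selectivity typical of the Stork–Zhao olefination, which places iodine cis to the alkynyl group.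

Step 9
Reactants: 8 ethyl (2E,4S,6S)-6-(TBS-oxy)-4-[(PMB-oxy)methyl]-4-methyl-7-oxohept-2-enoate; 10 (Z)-(4-iodopent-3-en-1-yn-1-yl)trimethylsilane
Product: 11 ethyl (2E,4S,6S,7R,8Z)-6-(TBS-oxy)-7-hydroxy-4-[(PMB-oxy)methyl]-4,8-dimethyl-11-(trimethylsilyl)undeca-2,8-dien-10-ynoate
Conditions: CrCl2, NiCl2 (cat.), DMSO, rt
Reagents that add atoms: none
Why: The alkenylchromium species of the Nozaki–Hiyama–Kishi reaction adds only to the aldehyde with retention of alkene geometry, and Felkin–Anh control by the α-silyloxy centre should favour the 1,2-anti carbinol at C1 (a temporary stereocentre).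

Step 10
Reactants: 11 ethyl (2E,4S,6S,7R,8Z)-6-(TBS-oxy)-7-hydroxy-4-[(PMB-oxy)methyl]-4,8-dimethyl-11-(trimethylsilyl)undeca-2,8-dien-10-ynoate
Product: 12 ethyl (2E,4S,6S,7E,9R)-6-(TBS-oxy)-9-(2-ethoxy-2-oxoethyl)-4-[(PMB-oxy)methyl]-4,8-dimethyl-11-(trimethylsilyl)undeca-2,7-dien-10-ynoate
Conditions: MeC(OEt)3, EtCO2H (cat.), xylene, 140 °C
Reagents that add atoms: triethyl orthoacetate, CCOC(C)(OCC)OCC
Why: Johnson–Claisen rearrangement through a chair with the C2-bearing substituent equatorial forms the C9–C11 bond on the alkene face from which the C1–O bond departs, so the C1 configuration is transferred to C9, the (E)-C1=C10 alkene forms and C11–C12 arrive as an ester (the slim (Z)-alkynyl group sits axial).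

Step 11
Reactants: 12 ethyl (2E,4S,6S,7E,9R)-6-(TBS-oxy)-9-(2-ethoxy-2-oxoethyl)-4-[(PMB-oxy)methyl]-4,8-dimethyl-11-(trimethylsilyl)undeca-2,7-dien-10-ynoate
Product: 13 (2E,4S,6S,7E,9R)-6-(TBS-oxy)-9-(2-hydroxyethyl)-4-[(PMB-oxy)methyl]-4,8-dimethyl-11-(trimethylsilyl)undeca-2,7-dien-10-yn-1-ol
Conditions: i-Bu2AlH (excess), CH2Cl2, −78 to 0 °C
Reagents that add atoms: none
Why: Excess i-Bu2AlH reduces both esters (1,2-reduction of the enoate to the allylic alcohol, reduction of the saturated ester to the C12 alcohol) without touching the alkynylsilane or the ethers.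

Step 12
Reactants: 13 (2E,4S,6S,7E,9R)-6-(TBS-oxy)-9-(2-hydroxyethyl)-4-[(PMB-oxy)methyl]-4,8-dimethyl-11-(trimethylsilyl)undeca-2,7-dien-10-yn-1-ol
Product: 14 (2E,4S,6S,7E,9S)-6-(TBS-oxy)-9-(2-hydroxyethyl)-4-[(PMB-oxy)methyl]-4,8-dimethylundeca-2,7-dien-10-yn-1-ol
Conditions: K2CO3 (cat.), MeOH, rt
Reagents that add atoms: none
Why: Carbonate-catalysed methanolysis of the alkynyl–silicon bond unmasks the terminal alkyne while the silyl ether stays (the C9 descriptor changes only by priority).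

Step 13
Reactants: 14 (2E,4S,6S,7E,9S)-6-(TBS-oxy)-9-(2-hydroxyethyl)-4-[(PMB-oxy)methyl]-4,8-dimethylundeca-2,7-dien-10-yn-1-ol
Product: 15 (2E,4S,6S,7E,9S)-6-(TBS-oxy)-9-(2-hydroxyethyl)-4-[(PMB-oxy)methyl]-4,8-dimethylundeca-2,7-dien-10-ynal
Conditions: MnO2, CH2Cl2, rt
Reagents that add atoms: none
Why: MnO2 oxidises only the allylic primary alcohol (chemoselective allylic oxidation) and so should give the (E)-enal at C7 beside the free C12 alcohol.

Step 14
Reactants: 15 (2E,4S,6S,7E,9S)-6-(TBS-oxy)-9-(2-hydroxyethyl)-4-[(PMB-oxy)methyl]-4,8-dimethylundeca-2,7-dien-10-ynal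
Product: 16 (2E,4S,6S,7E,9S)-6-(TBS-oxy)-9-[2-(TBS-oxy)ethyl]-4-[(PMB-oxy)methyl]-4,8-dimethylundeca-2,7-dien-10-ynal
Conditions: TBSCl, imidazole, CH2Cl2, 0 °C to rt
Reagents that add atoms: tert-butyldimethylsilyl chloride, CC(C)(C)[Si](C)(C)Cl
Why: Standard silylation of the primary C12 alcohol ensures that only the C19 oxygen is free in the next two steps.

Step 15
Reactants: 16 (2E,4S,6S,7E,9S)-6-(TBS-oxy)-9-[2-(TBS-oxy)ethyl]-4-[(PMB-oxy)methyl]-4,8-dimethylundeca-2,7-dien-10-ynal
Product: 17 (2E,4S,6S,7E,9S)-6-(TBS-oxy)-9-[2-(TBS-oxy)ethyl]-4-(hydroxymethyl)-4,8-dimethylundeca-2,7-dien-10-ynal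
Conditions: DDQ, CH2Cl2/pH 7 buffer, 0 °C
Reagents that add atoms: none
Why: DDQ cleaves the PMB ether oxidatively through the benzylic oxocarbenium ion and should spare the alkenes, the alkyne and the silyl ethers.

Step 16
Reactants: 17 (2E,4S,6S,7E,9S)-6-(TBS-oxy)-9-[2-(TBS-oxy)ethyl]-4-(hydroxymethyl)-4,8-dimethylundeca-2,7-dien-10-ynal
Product: 18 (2E,4S,6S,7E,9S)-4-(acetoxymethyl)-6-(TBS-oxy)-9-[2-(TBS-oxy)ethyl]-4,8-dimethylundeca-2,7-dien-10-ynal
Conditions: Ac2O, pyridine, DMAP (cat.), CH2Cl2, 0 °C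
Reagents that add atoms: acetic anhydride, CC(=O)OC(C)=O
Why: Acetylation of the only free hydroxyl installs the C19 acetate at a point after which no hydride, organometallic or strong base is used.

Step 17
Reactants: 18 (2E,4S,6S,7E,9S)-4-(acetoxymethyl)-6-(TBS-oxy)-9-[2-(TBS-oxy)ethyl]-4,8-dimethylundeca-2,7-dien-10-ynal
Product: 20 19-acetoxy-2α,12-bis(TBS-oxy)-13,14,15,16-tetranorlabd-8(17)-en-7α-ol, via ring-A aldehyde 19 (not isolated)
Conditions: Fe(acac)3 (cat.), PhSiH3 (excess, slow addition), EtOH/(CH2OH)2, 60 °C, high dilution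
Reagents that add atoms: none
Why: Proposed new method: an iron hydride formed from Fe(acac)3 and PhSiH3 transfers a hydrogen atom to C1 of the trisubstituted C1=C10 alkene, the tertiary C10 radical closes ring A by 6-exo-trig Giese addition to C5 of the enal, the α-formyl radical is reduced by divalent iron and protonated to aldehyde 19, and a second, slower hydrogen-atom transfer to alkyne carbon C17 gives the C8 vinyl radical, which closes ring B by 6-exo-trig attack on the C7 carbonyl before the alkoxy radical is reduced. The closest known reaction types are the iron-hydride-initiated reductive coupling of unactivated alkenes with enals and enones (first ring) and the iron-hydride-initiated cyclisation of alkene-derived radicals onto carbonyl groups together with 6-exo cyclisations of vinyl radicals onto aldehydes under tin hydride conditions (second ring); hydrogen-atom transfer to an alkyne in this setting is the unprecedented element. C5 and C10 should be set in a chair transition state in which the C2 silyloxy group is equatorial, which forces the C4 acetoxymethyl group axial, puts the enal arm at C5 equatorial (5α-H) and the smaller methyl of the C10 radical axial (10β), so that C2 relays through C4 to both centres. C7 should be set in the second chair, with the preset C9 side chain equatorial, the carbonyl oxygen turning out of the plane of the C8=C17 unit to avoid allylic 1,3-strain with the methylene, which gives the axial 7α-alcohol. The step needs the alkene to react before the alkyne and the α-formyl radical to be reduced before it can add 5-exo-dig to the alkyne; the much higher reactivity of trisubstituted alkenes toward metal hydrides and the fast reduction of α-carbonyl radicals by divalent iron should secure this order.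

Step 18
Reactants: 20 19-acetoxy-2α,12-bis(TBS-oxy)-13,14,15,16-tetranorlabd-8(17)-en-7α-ol
Product: 21 19-acetoxy-13,14,15,16-tetranorlabd-8(17)-ene-2α,7α,12-triol
Conditions: HF·pyridine, pyridine, THF, 0 °C to rt
Reagents that add atoms: none
Why: Buffered HF·pyridine cleaves both silyl ethers (fluoride-mediated desilylation) and should leave the acetate and the allylic alcohol intact.

Step 19
Reactants: 21 19-acetoxy-13,14,15,16-tetranorlabd-8(17)-ene-2α,7α,12-triol
Product: 22 19-acetoxy-12-iodo-13,14,15,16-tetranorlabd-8(17)-ene-2α,7α-diol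
Conditions: I2, PPh3, imidazole, THF, 0 °C
Reagents that add atoms: iodine, II
Why: Under Appel conditions the unhindered primary C12 alcohol should react far faster than the two secondary alcohols (SN2 displacement of the alkoxyphosphonium ion by iodide).

Step 20
Reactants: 23 but-2-yn-1-ol
Product: 24 (Z)-3-iodobut-2-en-1-ol
Conditions: NaAlH2(OCH2CH2OMe)2, THF, 0 °C to rt; then I2, −78 °C
Reagents that add atoms: iodine, II
Why: Hydroxyl-directed trans-hydroalumination of the propargylic alcohol and iodinolysis of the alkenylalanate place iodine cis to the carbinol carbon.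

Step 21
Reactants: 22 19-acetoxy-12-iodo-13,14,15,16-tetranorlabd-8(17)-ene-2α,7α-diol; 24 (Z)-3-iodobut-2-en-1-ol
Product: 25 19-acetoxylabda-8(17),13Z-diene-2α,7α,15-triol
Conditions: NiI2 (cat.), 4,4′-di-tert-butyl-2,2′-bipyridine, Zn, pyridine (cat.), DMPU, rt
Reagents that add atoms: none
Why: Nickel-catalysed reductive cross-electrophile coupling joins the alkyl iodide (through its radical) with the alkenyl iodide (through oxidative addition to zerovalent nickel) with retention of alkene geometry and tolerates free hydroxyls and the acetate, which should give the C12–C13 bond and the (13Z)-alkene.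

Step 22
Reactants: 25 19-acetoxylabda-8(17),13Z-diene-2α,7α,15-triol
Product: 26 19-acetoxy-2α,7α-dihydroxylabda-8(17),13Z-dien-15-al (target)
Conditions: TEMPO (cat.), PhI(OAc)2, CH2Cl2, rt
Reagents that add atoms: none
Why: The oxoammonium cycle of TEMPO with PhI(OAc)2 oxidises the primary allylic alcohol much faster than the secondary C2 and C7 alcohols (chemoselective oxidation) and, being neutral, should preserve the (Z)-enal.

**Compound list**

1 | (S)-5-[(trityloxy)methyl]dihydrofuran-2(3H)-one | O=C1CC[C@@H](COC(c2ccccc2)(c2ccccc2)c2ccccc2)O1 | starting material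
2 | (3S,5S)-3-[(PMB-oxy)methyl]-5-[(trityloxy)methyl]dihydrofuran-2(3H)-one | O=C1[C@H](COCc2ccc(OC)cc2)C[C@@H](COC(c2ccccc2)(c2ccccc2)c2ccccc2)O1 | intermediate
3 | (3R,5S)-3-[(PMB-oxy)methyl]-3-methyl-5-[(trityloxy)methyl]dihydrofuran-2(3H)-one | O=C1[C@@](C)(COCc2ccc(OC)cc2)C[C@@H](COC(c2ccccc2)(c2ccccc2)c2ccccc2)O1 | intermediate
4 | (3R,5S)-3-[(PMB-oxy)methyl]-3-methyl-5-[(trityloxy)methyl]tetrahydrofuran-2-ol (anomer mixture) | OC1[C@@](C)(COCc2ccc(OC)cc2)C[C@@H](COC(c2ccccc2)(c2ccccc2)c2ccccc2)O1 | intermediate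
5 | ethyl (2E,4S,6S)-6-hydroxy-4-[(PMB-oxy)methyl]-4-methyl-7-(trityloxy)hept-2-enoate | CCOC(=O)/C=C/[C@@](C)(COCc1ccc(OC)cc1)C[C@H](O)COC(c1ccccc1)(c1ccccc1)c1ccccc1 | intermediate
6 | ethyl (2E,4S,6S)-6-(TBS-oxy)-4-[(PMB-oxy)methyl]-4-methyl-7-(trityloxy)hept-2-enoate | CCOC(=O)/C=C/[C@@](C)(COCc1ccc(OC)cc1)C[C@H](O[Si](C)(C)C(C)(C)C)COC(c1ccccc1)(c1ccccc1)c1ccccc1 | intermediate
7 | ethyl (2E,4S,6S)-6-(TBS-oxy)-7-hydroxy-4-[(PMB-oxy)methyl]-4-methylhept-2-enoate | CCOC(=O)/C=C/[C@@](C)(COCc1ccc(OC)cc1)C[C@H](O[Si](C)(C)C(C)(C)C)CO | intermediate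
8 | ethyl (2E,4S,6S)-6-(TBS-oxy)-4-[(PMB-oxy)methyl]-4-methyl-7-oxohept-2-enoate | CCOC(=O)/C=C/[C@@](C)(COCc1ccc(OC)cc1)C[C@H](O[Si](C)(C)C(C)(C)C)C=O | intermediate
9 | 3-(trimethylsilyl)prop-2-ynal | C[Si](C)(C)C#CC=O | starting material
10 | (Z)-(4-iodopent-3-en-1-yn-1-yl)trimethylsilane | C[Si](C)(C)C#C/C=C(\I)C | intermediate
11 | ethyl (2E,4S,6S,7R,8Z)-6-(TBS-oxy)-7-hydroxy-4-[(PMB-oxy)methyl]-4,8-dimethyl-11-(trimethylsilyl)undeca-2,8-dien-10-ynoate | CCOC(=O)/C=C/[C@@](C)(COCc1ccc(OC)cc1)C[C@H](O[Si](C)(C)C(C)(C)C)[C@H](O)/C(C)=C\C#C[Si](C)(C)C | intermediate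
12 | ethyl (2E,4S,6S,7E,9R)-6-(TBS-oxy)-9-(2-ethoxy-2-oxoethyl)-4-[(PMB-oxy)methyl]-4,8-dimethyl-11-(trimethylsilyl)undeca-2,7-dien-10-ynoate | CCOC(=O)/C=C/[C@@](C)(COCc1ccc(OC)cc1)C[C@H](O[Si](C)(C)C(C)(C)C)/C=C(\C)[C@@H](CC(=O)OCC)C#C[Si](C)(C)C | intermediate
13 | (2E,4S,6S,7E,9R)-6-(TBS-oxy)-9-(2-hydroxyethyl)-4-[(PMB-oxy)methyl]-4,8-dimethyl-11-(trimethylsilyl)undeca-2,7-dien-10-yn-1-ol | OC/C=C/[C@@](C)(COCc1ccc(OC)cc1)C[C@H](O[Si](C)(C)C(C)(C)C)/C=C(\C)[C@@H](CCO)C#C[Si](C)(C)C | intermediate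
14 | (2E,4S,6S,7E,9S)-6-(TBS-oxy)-9-(2-hydroxyethyl)-4-[(PMB-oxy)methyl]-4,8-dimethylundeca-2,7-dien-10-yn-1-ol | OC/C=C/[C@@](C)(COCc1ccc(OC)cc1)C[C@H](O[Si](C)(C)C(C)(C)C)/C=C(\C)[C@@H](CCO)C#C | intermediate
15 | (2E,4S,6S,7E,9S)-6-(TBS-oxy)-9-(2-hydroxyethyl)-4-[(PMB-oxy)methyl]-4,8-dimethylundeca-2,7-dien-10-ynal | O=C/C=C/[C@@](C)(COCc1ccc(OC)cc1)C[C@H](O[Si](C)(C)C(C)(C)C)/C=C(\C)[C@@H](CCO)C#C | intermediate
16 | (2E,4S,6S,7E,9S)-6-(TBS-oxy)-9-[2-(TBS-oxy)ethyl]-4-[(PMB-oxy)methyl]-4,8-dimethylundeca-2,7-dien-10-ynal | O=C/C=C/[C@@](C)(COCc1ccc(OC)cc1)C[C@H](O[Si](C)(C)C(C)(C)C)/C=C(\C)[C@@H](CCO[Si](C)(C)C(C)(C)C)C#C | intermediate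
17 | (2E,4S,6S,7E,9S)-6-(TBS-oxy)-9-[2-(TBS-oxy)ethyl]-4-(hydroxymethyl)-4,8-dimethylundeca-2,7-dien-10-ynal | O=C/C=C/[C@@](C)(CO)C[C@H](O[Si](C)(C)C(C)(C)C)/C=C(\C)[C@@H](CCO[Si](C)(C)C(C)(C)C)C#C | intermediate
18 | (2E,4S,6S,7E,9S)-4-(acetoxymethyl)-6-(TBS-oxy)-9-[2-(TBS-oxy)ethyl]-4,8-dimethylundeca-2,7-dien-10-ynal | O=C/C=C/[C@@](C)(COC(C)=O)C[C@H](O[Si](C)(C)C(C)(C)C)/C=C(\C)[C@@H](CCO[Si](C)(C)C(C)(C)C)C#C | intermediate
19 | ring-A aldehyde: 19-acetoxy-2α,12-bis(TBS-oxy)-13,14,15,16-tetranor-7,8-secolabd-8(17)-yn-7-al (5α-H, 10β-methyl; not isolated) | O=CC[C@H]1[C@@](C)(COC(C)=O)C[C@H](O[Si](C)(C)C(C)(C)C)C[C@]1(C)[C@@H](CCO[Si](C)(C)C(C)(C)C)C#C | intermediate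
20 | 19-acetoxy-2α,12-bis(TBS-oxy)-13,14,15,16-tetranorlabd-8(17)-en-7α-ol | C=C1[C@H](O)C[C@H]2[C@@](C)(COC(C)=O)C[C@H](O[Si](C)(C)C(C)(C)C)C[C@]2(C)[C@H]1CCO[Si](C)(C)C(C)(C)C | intermediate
21 | 19-acetoxy-13,14,15,16-tetranorlabd-8(17)-ene-2α,7α,12-triol | C=C1[C@H](O)C[C@H]2[C@@](C)(COC(C)=O)C[C@H](O)C[C@]2(C)[C@H]1CCO | intermediate
22 | 19-acetoxy-12-iodo-13,14,15,16-tetranorlabd-8(17)-ene-2α,7α-diol | C=C1[C@H](O)C[C@H]2[C@@](C)(COC(C)=O)C[C@H](O)C[C@]2(C)[C@H]1CCI | intermediate
23 | but-2-yn-1-ol | CC#CCO | starting material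
24 | (Z)-3-iodobut-2-en-1-ol | I/C(C)=C\CO | intermediate
25 | 19-acetoxylabda-8(17),13Z-diene-2α,7α,15-triol | C=C1[C@H](O)C[C@H]2[C@@](C)(COC(C)=O)C[C@H](O)C[C@]2(C)[C@H]1CC/C(C)=C\CO | intermediate
26 | 19-acetoxy-2α,7α-dihydroxylabda-8(17),13Z-dien-15-al | C=C1[C@H](O)C[C@H]2[C@@](C)(COC(C)=O)C[C@H](O)C[C@]2(C)[C@H]1CC/C(C)=C\C=O | target

**Step count and risks**

Total step count: 22. Longest linear sequence: 20 steps (steps 1–7, 9–19, 21, 22).

Steps most likely to fail:

1. Step 17 (the new cascade). Process at risk: hydrogen-atom transfer to the terminal alkyne may be too slow, or the vinyl radical may be reduced before it reaches the carbonyl group, so that the cascade stops after ring A; facial selectivity at C7 may also be low. Fallback with known chemistry: it sets out from 18. The iron-hydride Giese cyclisation alone (Fe(acac)3, PhSiH3 in small excess, EtOH, 60 °C) is stopped at ring-A aldehyde 19, which is isolated. Ring B is then closed separately by a samarium ketyl–alkyne 6-exo-dig cyclisation (SmI2, HMPA, t-BuOH, THF, 0 °C), in which the bulky samarium alkoxide should also avoid the plane of the forming C8=C17 unit. It comes back to the route at 20 and makes no compound outside the list.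

2. Step 9. Process at risk: a weak Felkin–Anh facial bias in the addition to the α-silyloxy aldehyde would give both C1 carbinol epimers and erode C9 after the rearrangement. Fallback: it sets out from 11 obtained as the epimer mixture. Oxidation (Dess–Martin periodinane) should give ethyl (2E,4S,6S,8Z)-6-(TBS-oxy)-4-[(PMB-oxy)methyl]-4,8-dimethyl-7-oxo-11-(trimethylsilyl)undeca-2,8-dien-10-ynoate F1. Reagent-controlled Corey–Bakshi–Shibata reduction ((R)-2-methyl-CBS-oxazaborolidine, catecholborane, −78 °C, the enynyl group acting as the large substituent) should then return the 7R alcohol; it comes back at 11.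

3. Step 21. Process at risk: hydrodehalogenation or homocoupling of the alkyl iodide and partial loss of the Z geometry at the alkenylnickel stage. Fallback: it sets out from 22. Both secondary alcohols are silylated (Et3SiOTf, 2,6-lutidine) to 19-acetoxy-12-iodo-2α,7α-bis(triethylsilyloxy)-13,14,15,16-tetranorlabd-8(17)-ene F2. Zinc insertion (Zn, LiCl, THF) and Negishi coupling (Pd2(dba)3, SPhos) with (Z)-tert-butyl[(3-iodobut-2-en-1-yl)oxy]dimethylsilane F3 (from 24, TBSCl, imidazole) should give 19-acetoxy-15-(TBS-oxy)-2α,7α-bis(triethylsilyloxy)labda-8(17),13Z-diene F4. HF·pyridine removes the three silyl groups, and the sequence comes back at 25.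

**Further compounds**

F0 | step 17 | none | none
F1 | step 9 | ethyl (2E,4S,6S,8Z)-6-(TBS-oxy)-4-[(PMB-oxy)methyl]-4,8-dimethyl-7-oxo-11-(trimethylsilyl)undeca-2,8-dien-10-ynoate | CCOC(=O)/C=C/[C@@](C)(COCc1ccc(OC)cc1)C[C@H](O[Si](C)(C)C(C)(C)C)C(=O)/C(C)=C\C#C[Si](C)(C)C
F2 | step 21 | 19-acetoxy-12-iodo-2α,7α-bis(triethylsilyloxy)-13,14,15,16-tetranorlabd-8(17)-ene | C=C1[C@H](O[Si](CC)(CC)CC)C[C@H]2[C@@](C)(COC(C)=O)C[C@H](O[Si](CC)(CC)CC)C[C@]2(C)[C@H]1CCI
F3 | step 21 | (Z)-tert-butyl[(3-iodobut-2-en-1-yl)oxy]dimethylsilane | I/C(C)=C\CO[Si](C)(C)C(C)(C)C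
F4 | step 21 | 19-acetoxy-15-(TBS-oxy)-2α,7α-bis(triethylsilyloxy)labda-8(17),13Z-diene | C=C1[C@H](O[Si](CC)(CC)CC)C[C@H]2[C@@](C)(COC(C)=O)C[C@H](O[Si](CC)(CC)CC)C[C@]2(C)[C@H]1CC/C(C)=C\CO[Si](C)(C)C(C)(C)C
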